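The quinone ring is built, not bought: it is cut at the bond between the carbonyl carbon that neighbours the indol-3-yl-bearing carbon and the methoxy-bearing carbon that neighbours the 7-prenylindol-3-yl-bearing carbon. In one thermal operation a 4-alkenyl-4-hydroxycyclobutenone opens (4π) to a dienylketene whose 6π-electrocyclization forges that bond and closes the six-membered ring; enolization and Ag2O oxidation give the fully substituted 2,5-dimethoxy-3,6-diaryl-1,4-benzoquinone. The step exploits the para-dioxygenated ring in which every carbonyl is flanked by a methoxy-bearing and an indolyl-bearing carbon. The precursor comes from 3-(indol-3-yl)-4-methoxycyclobutenedione and a 1-(7-prenylindol-3-yl)-2-methoxyvinyllithium.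

Key step: step 9

Remark: compounds 15 and 17 are racemic (one stereocentre each, both erased on aromatization), so the route needs no stereocontrol beyond the double-bond geometry set in step 4.

Step 1
Reactants: 1 7-bromo-1H-indole; 2 tributyl(3-methylbut-2-en-1-yl)stannane
Product: 3 7-(3-methylbut-2-en-1-yl)-1H-indole
Conditions: Pd(PPh3)4 (5 mol %), DMF, 100 °C
Reagents that add atoms: none
Why: Stille coupling, in which zerovalent palladium inserts into the C7–Br bond, the prenyl group is transferred from tin and reductive elimination at the unsubstituted allyl terminus should give the linear prenyl arene, the free N–H being tolerated.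

Step 2
Reactants: 3 7-(3-methylbut-2-en-1-yl)-1H-indole; 4 methoxyacetyl chloride
Product: 5 2-methoxy-1-[7-(3-methylbut-2-en-1-yl)-1H-indol-3-yl]ethan-1-one
Conditions: Et2AlCl, CH2Cl2, 0 °C; then 4, 0 °C
Reagents that add atoms: none
Why: Friedel–Crafts acylation at the nucleophilic C3 of the indole under Et2AlCl, which activates the acid chloride and consumes the HCl so that neither the N–H nor the prenyl double bond is attacked.

Step 3
Reactants: 5 2-methoxy-1-[7-(3-methylbut-2-en-1-yl)-1H-indol-3-yl]ethan-1-one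
Product: 6 2-methoxy-1-[7-(3-methylbut-2-en-1-yl)-1-(phenylsulfonyl)-1H-indol-3-yl]ethan-1-one
Conditions: NaH, THF, 0 °C; PhSO2Cl, 0 °C to rt
Reagents that add atoms: benzenesulfonyl chloride, O=S(=O)(Cl)c1ccccc1
Why: N-sulfonylation of the sodium indolide (the N–H of a 3-acylindole is far more acidic than the α-CH2), giving a nitrogen group that is inert to amide bases, to palladium catalysis and to MeLi at –78 °C.

Step 4
Reactants: 6 2-methoxy-1-[7-(3-methylbut-2-en-1-yl)-1-(phenylsulfonyl)-1H-indol-3-yl]ethan-1-one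
Product: 7 (Z)-2-methoxy-1-[7-(3-methylbut-2-en-1-yl)-1-(phenylsulfonyl)-1H-indol-3-yl]ethenyl trifluoromethanesulfonate
Conditions: KN(SiMe3)2 (1.05 equiv), THF, –78 °C; PhNTf2, –78 to 0 °C
Reagents that add atoms: N-phenylbis(trifluoromethanesulfonimide), O=S(=O)(N(c1ccccc1)S(=O)(=O)C(F)(F)F)C(F)(F)F
Why: Kinetic enolization and O-sulfonylation of the potassium enolate, whose geometry (methoxy cis to the enolate oxygen through chelation of potassium and avoidance of A(1,3) strain with the indole) should fix the (Z)-triflate with OTf cis to OMe.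

Step 5
Reactants: 7 (Z)-2-methoxy-1-[7-(3-methylbut-2-en-1-yl)-1-(phenylsulfonyl)-1H-indol-3-yl]ethenyl trifluoromethanesulfonate
Product: 8 3-[(Z)-2-methoxy-1-(trimethylstannyl)ethenyl]-7-(3-methylbut-2-en-1-yl)-1-(phenylsulfonyl)-1H-indole
Conditions: Me3SnSnMe3 (1.5 equiv), Pd(PPh3)4 (5 mol %), LiCl, THF, 60 °C
Reagents that add atoms: hexamethylditin, C[Sn](C)(C)[Sn](C)(C)C
Why: Palladium-catalyzed stannylation of a vinyl triflate with a distannane (oxidative addition, chloride-assisted Sn–Sn transmetalation, reductive elimination), which proceeds with retention of the double-bond geometry.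

Step 6
Reactants: 9 1H-indole; 10 3,4-dichlorocyclobut-3-ene-1,2-dione (squaric acid dichloride)
Product: 12 3-(1H-indol-3-yl)-4-methoxycyclobut-3-ene-1,2-dione, via chlorocyclobutenedione 11 (not isolated)
Conditions: Et2O, 0 °C to rt; then MeOH, rt
Reagents that add atoms: methanol, CO
Why: Uncatalyzed Friedel–Crafts reaction of the vinylogous acid chloride at indole C3 by addition–elimination, the first indolyl group deactivating the second chloride towards further arylation, followed by methanolysis of that remaining vinylogous acid chloride.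

Step 7
Reactants: 12 3-(1H-indol-3-yl)-4-methoxycyclobut-3-ene-1,2-dione
Product: 13 tert-butyl 3-(2-methoxy-3,4-dioxocyclobut-1-en-1-yl)-1H-indole-1-carboxylate
Conditions: Boc2O, DMAP (5 mol %), CH2Cl2, 0 °C to rt
Reagents that add atoms: di-tert-butyl dicarbonate, CC(C)(C)OC(=O)OC(=O)OC(C)(C)C
Why: DMAP-catalyzed N-acylation of the acidic vinylogous-amide N–H, which removes the acidic proton and weakens donation of the indole into the ring so that the methoxy group alone decides which carbonyl is the more electrophilic in step 8.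

Step 8
Reactants: 8 3-[(Z)-2-methoxy-1-(trimethylstannyl)ethenyl]-7-(3-methylbut-2-en-1-yl)-1-(phenylsulfonyl)-1H-indole; 13 tert-butyl 3-(2-methoxy-3,4-dioxocyclobut-1-en-1-yl)-1H-indole-1-carboxylate
Product: 15 tert-butyl 3-{3-hydroxy-2-methoxy-3-[(Z)-2-methoxy-1-[7-(3-methylbut-2-en-1-yl)-1-(phenylsulfonyl)-1H-indol-3-yl]ethenyl]-4-oxocyclobut-1-en-1-yl}-1H-indole-1-carboxylate (racemic), via vinyllithium 14 (not isolated)
Conditions: MeLi (1.0 equiv), THF, –78 °C; then 13, THF, –78 °C; aq. NH4Cl; crude product taken on without chromatography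
Reagents that add atoms: none
Why: Tin–lithium exchange with retention gives an α-aryl vinyllithium whose lithium is cis to the methoxy group (the stable, internally coordinated isomer), and this should add 1,2 to the ketone carbonyl next to the methoxy-bearing ring carbon, the other carbonyl being deactivated as a vinylogous ester; the new carbinol stereocentre forms as a racemate and is erased in step 9.

Step 9
Reactants: 15 tert-butyl 3-{3-hydroxy-2-methoxy-3-[(Z)-2-methoxy-1-[7-(3-methylbut-2-en-1-yl)-1-(phenylsulfonyl)-1H-indol-3-yl]ethenyl]-4-oxocyclobut-1-en-1-yl}-1H-indole-1-carboxylate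
Product: 19 tert-butyl 3-{2,5-dimethoxy-3,6-dioxo-4-[7-(3-methylbut-2-en-1-yl)-1-(phenylsulfonyl)-1H-indol-3-yl]cyclohexa-1,4-dien-1-yl}-1H-indole-1-carboxylate, via dienylketene 16 (not isolated), via cyclohexadienone 17 (not isolated), via hydroquinone 18 (not isolated)
Conditions: toluene (degassed), 110 °C; then Ag2O, rt
Reagents that add atoms: none
Why: Heating opens the cyclobutenone by conrotatory 4π-electrocyclic cleavage of its C1–C4 bond, the hydroxyl rotating outward (donor torquoselectivity) so that the alkenyl group ends up cis to the ketene in dienylketene 16. Disrotatory 6π-electrocyclization then joins the ketene carbon (the carbon next to the Boc-indolyl-bearing carbon) to the methoxy-bearing vinyl terminus and closes the six-membered carbocycle as 2,4-cyclohexadienone 17; the closure is pericyclic, not a polar exo or endo attack. Enolization of the C6–H of 17 gives hydroquinone 18, which Ag2O dehydrogenates to the quinone. The closest known reaction type is the Moore–Liebeskind ring expansion of 4-alkenyl-4-hydroxycyclobutenones to hydroquinones and quinones. No stereocentre survives, since the carbinol centre of 15 and the C6 centre of 17 are both erased on aromatization. The step needs outward rotation of the hydroxyl (otherwise it traps the ketene as a furanone), closure onto the vinyl carbon and not an indole position (only the vinyl terminus reaches the ketene in a six-membered array) and enolization faster than loss of methanol; the substituent pattern, the triene geometry and the acid-free medium are meant to secure these.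

Step 10
Reactants: 19 tert-butyl 3-{2,5-dimethoxy-3,6-dioxo-4-[7-(3-methylbut-2-en-1-yl)-1-(phenylsulfonyl)-1H-indol-3-yl]cyclohexa-1,4-dien-1-yl}-1H-indole-1-carboxylate
Product: 20 2,5-dimethoxy-3-(1H-indol-3-yl)-6-[7-(3-methylbut-2-en-1-yl)-1H-indol-3-yl]cyclohexa-2,5-diene-1,4-dione (CNP0256613.0)
Conditions: NaOMe (2.5 equiv), dry MeOH/THF, 0 °C; AcOH quench
Reagents that add atoms: none
Why: Methoxide should cleave both nitrogen groups by attack at the carbamate carbonyl and at sulfur, the 3-quinonyl indolides being good leaving groups, while any addition of methoxide to the methoxy-bearing quinone carbons is degenerate and the prenyl group is inert.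

Compound list
1 | 7-bromo-1H-indole | Brc1cccc2cc[nH]c12 | starting material
2 | tributyl(3-methylbut-2-en-1-yl)stannane | CCCC[Sn](CCCC)(CCCC)CC=C(C)C | starting material
3 | 7-(3-methylbut-2-en-1-yl)-1H-indole | CC(C)=CCc1cccc2cc[nH]c12 | intermediate
4 | methoxyacetyl chloride | COCC(Cl)=O | starting material
5 | 2-methoxy-1-[7-(3-methylbut-2-en-1-yl)-1H-indol-3-yl]ethan-1-one | COCC(=O)c1c[nH]c2c(CC=C(C)C)cccc12 | intermediate
6 | 2-methoxy-1-[7-(3-methylbut-2-en-1-yl)-1-(phenylsulfonyl)-1H-indol-3-yl]ethan-1-one | COCC(=O)c1cn(S(=O)(=O)c2ccccc2)c2c(CC=C(C)C)cccc12 | intermediate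
7 | (Z)-2-methoxy-1-[7-(3-methylbut-2-en-1-yl)-1-(phenylsulfonyl)-1H-indol-3-yl]ethenyl trifluoromethanesulfonate | CO/C=C(\OS(=O)(=O)C(F)(F)F)c1cn(S(=O)(=O)c2ccccc2)c2c(CC=C(C)C)cccc12 | intermediate
8 | 3-[(Z)-2-methoxy-1-(trimethylstannyl)ethenyl]-7-(3-methylbut-2-en-1-yl)-1-(phenylsulfonyl)-1H-indole | CO/C=C(\[Sn](C)(C)C)c1cn(S(=O)(=O)c2ccccc2)c2c(CC=C(C)C)cccc12 | intermediate
9 | 1H-indole | c1ccc2[nH]ccc2c1 | starting material
10 | 3,4-dichlorocyclobut-3-ene-1,2-dione (squaric acid dichloride) | O=C1C(=O)C(Cl)=C1Cl | starting material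
11 | 3-chloro-4-(1H-indol-3-yl)cyclobut-3-ene-1,2-dione (not isolated) | O=C1C(=O)C(Cl)=C1c1c[nH]c2ccccc12 | intermediate
12 | 3-(1H-indol-3-yl)-4-methoxycyclobut-3-ene-1,2-dione | COC1=C(c2c[nH]c3ccccc23)C(=O)C1=O | intermediate
13 | tert-butyl 3-(2-methoxy-3,4-dioxocyclobut-1-en-1-yl)-1H-indole-1-carboxylate | COC1=C(c2cn(C(=O)OC(C)(C)C)c3ccccc23)C(=O)C1=O | intermediate
14 | {2-methoxy-1-[7-(3-methylbut-2-en-1-yl)-1-(phenylsulfonyl)-1H-indol-3-yl]ethenyl}lithium, lithium cis to methoxy (not isolated) | CO/C=C(\[Li])c1cn(S(=O)(=O)c2ccccc2)c2c(CC=C(C)C)cccc12 | intermediate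
15 | tert-butyl 3-{3-hydroxy-2-methoxy-3-[(Z)-2-methoxy-1-[7-(3-methylbut-2-en-1-yl)-1-(phenylsulfonyl)-1H-indol-3-yl]ethenyl]-4-oxocyclobut-1-en-1-yl}-1H-indole-1-carboxylate (racemic) | CO/C=C(\C1(O)C(OC)=C(c2cn(C(=O)OC(C)(C)C)c3ccccc23)C1=O)c1cn(S(=O)(=O)c2ccccc2)c2c(CC=C(C)C)cccc12 | intermediate
16 | dienylketene from ring opening of 15, hydroxyl outward and alkenyl group cis to the ketene (not isolated) | O=C=C(c1cn(C(=O)OC(C)(C)C)c2ccccc12)/C(OC)=C(/O)\C(c1cn(S(=O)(=O)c2ccccc2)c2c(CC=C(C)C)cccc12)=C/OC | intermediate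
17 | tert-butyl 3-{3-hydroxy-2,5-dimethoxy-6-oxo-4-[7-(3-methylbut-2-en-1-yl)-1-(phenylsulfonyl)-1H-indol-3-yl]cyclohexa-1,3-dien-1-yl}-1H-indole-1-carboxylate (racemic, not isolated) | COC1C(=O)C(c2cn(C(=O)OC(C)(C)C)c3ccccc23)=C(OC)C(O)=C1c1cn(S(=O)(=O)c2ccccc2)c2c(CC=C(C)C)cccc12 | intermediate
18 | tert-butyl 3-{2,5-dihydroxy-3,6-dimethoxy-4-[7-(3-methylbut-2-en-1-yl)-1-(phenylsulfonyl)-1H-indol-3-yl]phenyl}-1H-indole-1-carboxylate (not isolated) | COc1c(O)c(-c2cn(C(=O)OC(C)(C)C)c3ccccc23)c(OC)c(O)c1-c1cn(S(=O)(=O)c2ccccc2)c2c(CC=C(C)C)cccc12 | intermediate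
19 | tert-butyl 3-{2,5-dimethoxy-3,6-dioxo-4-[7-(3-methylbut-2-en-1-yl)-1-(phenylsulfonyl)-1H-indol-3-yl]cyclohexa-1,4-dien-1-yl}-1H-indole-1-carboxylate | COC1=C(c2cn(C(=O)OC(C)(C)C)c3ccccc23)C(=O)C(OC)=C(c2cn(S(=O)(=O)c3ccccc3)c3c(CC=C(C)C)cccc23)C1=O | intermediate
20 | 2,5-dimethoxy-3-(1H-indol-3-yl)-6-[7-(3-methylbut-2-en-1-yl)-1H-indol-3-yl]cyclohexa-2,5-diene-1,4-dione (CNP0256613.0) | COC1=C(c2c[nH]c3ccccc23)C(=O)C(OC)=C(c2c[nH]c3c(CC=C(C)C)cccc23)C1=O | target

Total step count: 10
Longest linear sequence: 8 steps (steps 1, 2, 3, 4, 5, 8, 9 and 10)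

Steps most likely to fail

Step 9. The cyclohexadienone may expel methanol by β-elimination through its enol faster than it tautomerizes to the hydroquinone. The methoxy group that points into the forming ring may also slow the 6π closure enough for such side paths to compete. The fallback makes the elimination the intended course and sets out from 15. Heating 15 in toluene at 110 °C with a catalytic amount of pyridinium p-toluenesulfonate should give, through 16 and 17, the methanol-loss quinone tert-butyl 3-{2-methoxy-3,6-dioxo-4-[7-(3-methylbut-2-en-1-yl)-1-(phenylsulfonyl)-1H-indol-3-yl]cyclohexa-1,4-dien-1-yl}-1H-indole-1-carboxylate F1, which is already at the quinone oxidation level and carries the same newly made ring bond. The missing methoxy group is then put back at the only unsubstituted ring carbon by ZnCl2-promoted conjugate addition of methanol (giving hydroquinone 18) and reoxidation with Ag2O, which brings the route back at 19.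

Step 8. The vinyllithium may lose lithium methoxide by β-elimination on warming or take up a proton from an indole C2–H. A small excess of MeLi or the wrong carbonyl regiochemistry would also erode the addition. The fallback sets out from 8 and replaces lithium by magnesium. Iododestannylation of 8 with I2 (CH2Cl2, 0 °C) should give, with retention, 3-[(Z)-1-iodo-2-methoxyethenyl]-7-(3-methylbut-2-en-1-yl)-1-(phenylsulfonyl)-1H-indole F2. Iodine–magnesium exchange with i-PrMgCl·LiCl (THF, –40 °C) then gives chloro{(Z)-2-methoxy-1-[7-(3-methylbut-2-en-1-yl)-1-(phenylsulfonyl)-1H-indol-3-yl]ethenyl}magnesium F3 (not isolated), which is less basic and far less prone to β-elimination. Its addition to 13 at –78 to –40 °C comes back to the route at 15.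

Step 5. Stannylation of the hindered, electron-rich enol triflate may stall after oxidative addition, or the product may couple with unreacted triflate to a diene dimer; the triflate itself may also be lost to hydrolysis on handling. The fallback avoids both the triflate and the palladium step and sets out from 3:
- Vilsmeier formylation of 3 (POCl3, DMF; aqueous NaOH) gives 7-(3-methylbut-2-en-1-yl)-1H-indole-3-carbaldehyde F4.
- N-sulfonylation (NaH, PhSO2Cl) gives 7-(3-methylbut-2-en-1-yl)-1-(phenylsulfonyl)-1H-indole-3-carbaldehyde F5.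
- Wittig reaction with Ph3P=CHOMe (from MeOCH2PPh3Cl and KOt-Bu) gives 3-(2-methoxyethenyl)-7-(3-methylbut-2-en-1-yl)-1-(phenylsulfonyl)-1H-indole F6 as an E/Z mixture.
- Addition of one equivalent of Br2 to the enol ether at –78 °C and dehydrobromination with DBU should give 3-[(Z)-1-bromo-2-methoxyethenyl]-7-(3-methylbut-2-en-1-yl)-1-(phenylsulfonyl)-1H-indole F7.
- Bromine–lithium exchange with t-BuLi (2 equiv, –100 °C) gives vinyllithium 14, and addition to 13 as in step 8 brings the route back at 15.

Further compounds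
F1 | step 9 | tert-butyl 3-{2-methoxy-3,6-dioxo-4-[7-(3-methylbut-2-en-1-yl)-1-(phenylsulfonyl)-1H-indol-3-yl]cyclohexa-1,4-dien-1-yl}-1H-indole-1-carboxylate | COC1=C(c2cn(C(=O)OC(C)(C)C)c3ccccc23)C(=O)C=C(c2cn(S(=O)(=O)c3ccccc3)c3c(CC=C(C)C)cccc23)C1=O
F2 | step 8 | 3-[(Z)-1-iodo-2-methoxyethenyl]-7-(3-methylbut-2-en-1-yl)-1-(phenylsulfonyl)-1H-indole | CO/C=C(\I)c1cn(S(=O)(=O)c2ccccc2)c2c(CC=C(C)C)cccc12
F3 | step 8 | chloro{(Z)-2-methoxy-1-[7-(3-methylbut-2-en-1-yl)-1-(phenylsulfonyl)-1H-indol-3-yl]ethenyl}magnesium | CO/C=C(\[Mg]Cl)c1cn(S(=O)(=O)c2ccccc2)c2c(CC=C(C)C)cccc12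
F4 | step 5 | 7-(3-methylbut-2-en-1-yl)-1H-indole-3-carbaldehyde | O=Cc1c[nH]c2c(CC=C(C)C)cccc12
F5 | step 5 | 7-(3-methylbut-2-en-1-yl)-1-(phenylsulfonyl)-1H-indole-3-carbaldehyde | O=Cc1cn(S(=O)(=O)c2ccccc2)c2c(CC=C(C)C)cccc12
F6 | step 5 | 3-(2-methoxyethenyl)-7-(3-methylbut-2-en-1-yl)-1-(phenylsulfonyl)-1H-indole (E/Z mixture) | COC=Cc1cn(S(=O)(=O)c2ccccc2)c2c(CC=C(C)C)cccc12
F7 | step 5 | 3-[(Z)-1-bromo-2-methoxyethenyl]-7-(3-methylbut-2-en-1-yl)-1-(phenylsulfonyl)-1H-indole | CO/C=C(\Br)c1cn(S(=O)(=O)c2ccccc2)c2c(CC=C(C)C)cccc12
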